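## Retrosynthetic overview

1. Target ⇐ desilylation ⇐ ring-closing metathesis at C2=C3, which closes the cyclodecadiene last.
2. Metathesis substrate ⇐ Yamaguchi acylation of the C8 alcohol with (2Z)-2-(TBS-oxymethyl)but-2-enoic acid (made from crotonaldehyde).
3. α-Methylene cis-γ-lactone ⇐ intermolecular indium Barbier allylation forming C6–C7 between (2Z)-3-methylpenta-2,4-dienal and a (Z)-2-(bromomethyl)enoate, then lactonisation.
4. Allyl bromide ⇐ Morita–Baylis–Hillman reaction and SN2′ bromination of an α-silyloxy aldehyde ⇐ Sharpless epoxidation of a dienol ⇐ Cu-catalysed opening of methyl (R)-glycidate by a dienyl Grignard from but-2-yne-1,4-diol.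
5. Ring order: oxirane (step 8) → γ-lactone (step 15) → ten-membered carbocycle (step 22).

Assumption 1: macrocycles are named with germacrane locants (C6 lactone carbinol carbon, C7 ring fusion, C8 acyloxy carbon, C1/C10 oxirane, C14 = CH2O on C10, C15 = CH3 on C4, C11=C13 exocyclic methylene, C12 lactone C=O); PMB = 4-methoxybenzyl, TES = triethylsilyl, TBS = tert-butyldimethylsilyl.
Assumption 2: the CIP descriptor at C7 changes between R and S along the route only because O-silyl, O-H and O-acyl change substituent priority; the centre is never inverted.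
Assumption 3: organometallic intermediates are drawn in their simplest monomeric form (allylindium as RInBr2) and aqueous work-up is taken as hydrolysis by water.

## Route

Step 1
Reactants: 1 but-2-yne-1,4-diol
Product: 2 4-(4-methoxybenzyloxy)but-2-yn-1-ol
Conditions: NaH (1.0 equiv), PMBCl (1.0 equiv), TBAI (cat.), THF/DMF, 0 °C → rt; diol 1 in 3-fold excess
Reagents that add atoms: 4-methoxybenzyl chloride, COc1ccc(CCl)cc1
Why: Williamson ether synthesis in which the excess of the symmetric diol secures the mono-ether; no stereocentre is involved.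

Step 2
Reactants: 2 4-(4-methoxybenzyloxy)but-2-yn-1-ol
Product: 4 (2Z)-3-iodo-4-(4-methoxybenzyloxy)but-2-en-1-ol, via cyclic vinylalanate 3 (not isolated)
Conditions: Red-Al (1.5 equiv), THF, 0 °C → rt; then I2, THF, −78 → 0 °C
Reagents that add atoms: iodine, II
Why: Hydroxyl-directed trans-hydroalumination puts aluminium on the distal alkyne carbon cis to the carbinol carbon, and iodinolysis with retention gives the (Z)-iodoalkene that later fixes the cis relation of C2 and C9 on the oxirane.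

Step 3
Reactants: 4 (2Z)-3-iodo-4-(4-methoxybenzyloxy)but-2-en-1-ol
Product: 5 (2Z)-3-iodo-4-(4-methoxybenzyloxy)but-2-enal
Conditions: MnO2 (15 equiv), CH2Cl2, 0 °C → rt, dark
Reagents that add atoms: none
Why: Allylic oxidation with MnO2 is neutral and heterogeneous, touches only the allylic alcohol and leaves the Z-iodoalkene geometry intact.

Step 4
Reactants: 5 (2Z)-3-iodo-4-(4-methoxybenzyloxy)but-2-enal
Product: 6 (2Z)-2-iodo-1-(4-methoxybenzyloxy)penta-2,4-diene
Conditions: Ph3PCH3Br, KHMDS, THF, −78 → 0 °C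
Reagents that add atoms: methyltriphenylphosphonium bromide, C[P+](c1ccccc1)(c1ccccc1)c1ccccc1.[Br-]
Why: Wittig methylenation in which the non-stabilised ylide adds 1,2 to the aldehyde at low temperature; no stereocentre is created and the C–I alkene geometry is untouched.

Step 5
Reactants: 6 (2Z)-2-iodo-1-(4-methoxybenzyloxy)penta-2,4-diene, 7 methyl (2R)-oxirane-2-carboxylate [methyl (R)-glycidate]
Product: 10 methyl (2R,4E)-2-hydroxy-4-[(4-methoxybenzyloxy)methyl]hepta-4,6-dienoate, via dienyllithium 8 (not isolated), via dienylmagnesium bromide 9 (not isolated)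
Conditions: t-BuLi (2.1 equiv), Et2O, −78 °C; MgBr2·OEt2, −78 °C; CuI (10 mol %), then 7, THF, −40 → −20 °C
Reagents that add atoms: none
Why: Iodine–lithium exchange and transmetalation retain the alkene geometry, and the copper-catalysed SN2 epoxide opening occurs at the unsubstituted C3 of the glycidate, so the C8 stereocentre is taken unchanged from (R)-glycidate.

Step 6
Reactants: 10 methyl (2R,4E)-2-hydroxy-4-[(4-methoxybenzyloxy)methyl]hepta-4,6-dienoate
Product: 11 methyl (2R,4E)-4-[(4-methoxybenzyloxy)methyl]-2-(triethylsilyloxy)hepta-4,6-dienoate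
Conditions: TESCl, imidazole, DMAP (cat.), CH2Cl2, 0 °C
Reagents that add atoms: chlorotriethylsilane, CC[Si](Cl)(CC)CC
Why: Silylation of the secondary alcohol under imidazole conditions that do not epimerise the α-stereocentre.

Step 7
Reactants: 11 methyl (2R,4E)-4-[(4-methoxybenzyloxy)methyl]-2-(triethylsilyloxy)hepta-4,6-dienoate
Product: 12 methyl (2R,4E)-4-(hydroxymethyl)-2-(triethylsilyloxy)hepta-4,6-dienoate
Conditions: DDQ (1.2 equiv), CH2Cl2/pH 7 buffer (10:1), 0 °C
Reagents that add atoms: none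
Why: Oxidative PMB cleavage by DDQ (benzylic hydride abstraction) under buffered conditions spares the TES ether and ester, and low temperature with near-stoichiometric DDQ prevents over-oxidation of the dienol.

Step 8
Reactants: 12 methyl (2R,4E)-4-(hydroxymethyl)-2-(triethylsilyloxy)hepta-4,6-dienoate
Product: 13 methyl (2R)-3-[(2R,3R)-3-ethenyl-2-(hydroxymethyl)oxiran-2-yl]-2-(triethylsilyloxy)propanoate
Conditions: Ti(OiPr)4 (10 mol %), D-(−)-diethyl tartrate (12 mol %), t-BuOOH (2 equiv), 4 Å MS, CH2Cl2, −20 °C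
Reagents that add atoms: tert-butyl hydroperoxide, CC(C)(C)OO
Why: Sharpless asymmetric epoxidation in which the Ti–D-(−)-tartrate complex epoxidises only the allylic-alcohol alkene and delivers oxygen to the face that gives the (2R,3R)-oxirane (C10 and C1 of the target), the alkene geometry fixing C2 cis to C9.

Step 9
Reactants: 13 methyl (2R)-3-[(2R,3R)-3-ethenyl-2-(hydroxymethyl)oxiran-2-yl]-2-(triethylsilyloxy)propanoate
Product: 14 methyl (2R)-3-[(2R,3R)-2-(TBS-oxymethyl)-3-ethenyloxiran-2-yl]-2-(triethylsilyloxy)propanoate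
Conditions: TBSCl, imidazole, DMF, 0 °C → rt
Reagents that add atoms: tert-butyldimethylsilyl chloride, CC(C)(C)[Si](C)(C)Cl
Why: Silylation of the primary epoxy alcohol under mild imidazole conditions that do not trigger Payne rearrangement.

Step 10
Reactants: 14 methyl (2R)-3-[(2R,3R)-2-(TBS-oxymethyl)-3-ethenyloxiran-2-yl]-2-(triethylsilyloxy)propanoate
Product: 15 (2R)-3-[(2R,3R)-2-(TBS-oxymethyl)-3-ethenyloxiran-2-yl]-2-(triethylsilyloxy)propanal
Conditions: DIBAL-H (1.1 equiv), CH2Cl2, −78 °C; Rochelle salt work-up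
Reagents that add atoms: none
Why: DIBAL-H partial reduction of the α-silyloxy ester stops at the chelated tetrahedral aluminate at −78 °C and gives the aldehyde without epimerisation at C8.

Step 11
Reactants: 15 (2R)-3-[(2R,3R)-2-(TBS-oxymethyl)-3-ethenyloxiran-2-yl]-2-(triethylsilyloxy)propanal, 16 methyl acrylate
Product: 17 methyl (4R)-5-[(2R,3R)-2-(TBS-oxymethyl)-3-ethenyloxiran-2-yl]-3-hydroxy-2-methylidene-4-(triethylsilyloxy)pentanoate (3-epimer mixture)
Conditions: DABCO (1.0 equiv), methyl acrylate (5 equiv), MeOH (2 equiv), rt, 3–5 d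
Reagents that add atoms: none
Why: Morita–Baylis–Hillman reaction in which the DABCO–acrylate enolate adds to the activated α-alkoxy aldehyde; the new carbinol centre is irrelevant because it is removed in step 12.

Step 12
Reactants: 17 methyl (4R)-5-[(2R,3R)-2-(TBS-oxymethyl)-3-ethenyloxiran-2-yl]-3-hydroxy-2-methylidene-4-(triethylsilyloxy)pentanoate
Product: 18 methyl (2Z,4R)-2-(bromomethyl)-5-[(2R,3R)-2-(TBS-oxymethyl)-3-ethenyloxiran-2-yl]-4-(triethylsilyloxy)pent-2-enoate
Conditions: NBS (1.3 equiv), Me2S (1.5 equiv), CH2Cl2, 0 °C → rt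
Reagents that add atoms: N-bromosuccinimide, O=C1CCC(=O)N1Br
Why: Corey–Kim-type activation followed by SN2′ attack of bromide gives the thermodynamically preferred (2Z)-2-(bromomethyl)enoate with C8 trans to the ester, under neutral conditions that epoxide and silyl ethers tolerate.

Step 13
Reactants: 19 (2Z)-3-methylpent-2-en-4-yn-1-ol
Product: 20 (2Z)-3-methylpenta-2,4-dien-1-ol
Conditions: H2 (1 atm), Lindlar catalyst, quinoline, EtOAc, 0 °C → rt
Reagents that add atoms: none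
Why: Lindlar semihydrogenation reduces the terminal alkyne to the vinyl group and does not touch the existing (Z)-trisubstituted alkene.

Step 14
Reactants: 20 (2Z)-3-methylpenta-2,4-dien-1-ol, 18 methyl (2Z,4R)-2-(bromomethyl)-5-[(2R,3R)-2-(TBS-oxymethyl)-3-ethenyloxiran-2-yl]-4-(triethylsilyloxy)pent-2-enoate
Product: 23 methyl (3S,4S,5Z)-3-{(1R)-2-[(2R,3R)-2-(TBS-oxymethyl)-3-ethenyloxiran-2-yl]-1-(triethylsilyloxy)ethyl}-4-hydroxy-6-methyl-2-methylideneocta-5,7-dienoate, via dienal 21 (not isolated), via allylindium dibromide 22 (not isolated)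
Conditions: (i) 20 (1.5 equiv), MnO2, CH2Cl2, 0 °C, filter, concentrate cold; (ii) 18, In powder (1.5 equiv), THF/H2O (3:1), 0 °C → rt
Reagents that add atoms: none
Why: Barbier-type carbonyl allylation (SE2′) through a chair six-membered transition state, in which the allylindium with C8 cis to CH2In gives the syn C6/C7 adduct and the aldehyde adds to the allyl face anti to the C9 chain while H-8 eclipses the alkene (A1,3 strain), setting C6 and C7 relative to C8 as in the target.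

Step 15
Reactants: 23 methyl (3S,4S,5Z)-3-{(1R)-2-[(2R,3R)-2-(TBS-oxymethyl)-3-ethenyloxiran-2-yl]-1-(triethylsilyloxy)ethyl}-4-hydroxy-6-methyl-2-methylideneocta-5,7-dienoate
Product: 24 (4S,5S)-4-{(1R)-2-[(2R,3R)-2-(TBS-oxymethyl)-3-ethenyloxiran-2-yl]-1-(triethylsilyloxy)ethyl}-3-methylidene-5-[(1Z)-2-methylbuta-1,3-dien-1-yl]oxolan-2-one
Conditions: NaH (0.2 equiv), THF, 0 °C
Reagents that add atoms: none
Why: Alkoxide-mediated intramolecular transesterification (5-exo-trig lactonisation) under aprotic basic conditions spares epoxide and silyl ethers, and the syn adduct gives the cis-lactone without touching a stereocentre.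

Step 16
Reactants: 24 (4S,5S)-4-{(1R)-2-[(2R,3R)-2-(TBS-oxymethyl)-3-ethenyloxiran-2-yl]-1-(triethylsilyloxy)ethyl}-3-methylidene-5-[(1Z)-2-methylbuta-1,3-dien-1-yl]oxolan-2-one
Product: 25 (4R,5S)-4-{(1R)-2-[(2R,3R)-2-(TBS-oxymethyl)-3-ethenyloxiran-2-yl]-1-hydroxyethyl}-3-methylidene-5-[(1Z)-2-methylbuta-1,3-dien-1-yl]oxolan-2-one
Conditions: HF·pyridine, excess pyridine, THF, 0 °C
Reagents that add atoms: none
Why: Fluoride desilylation in which the secondary TES ether is cleaved much faster than the primary TBS ether, and the pyridine buffer avoids acid-induced opening of the vinyl epoxide.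

Step 17
Reactants: 26 (2E)-but-2-enal (crotonaldehyde)
Product: 28 (2Z)-2-bromobut-2-enal, via 2,3-dibromobutanal 27 (not isolated)
Conditions: Br2, CH2Cl2, 0 °C; then Et3N, 0 °C → rt
Reagents that add atoms: bromine, BrBr
Why: Bromination of the alkene then E1cB dehydrobromination gives the thermodynamically preferred (Z)-α-bromoenal with Br cis to CH3.

Step 18
Reactants: 28 (2Z)-2-bromobut-2-enal
Product: 29 (2Z)-2-bromobut-2-en-1-ol
Conditions: NaBH4, CeCl3·7H2O, MeOH, 0 °C
Reagents that add atoms: none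
Why: Luche reduction gives clean 1,2-reduction of the enal with retention of alkene geometry.

Step 19
Reactants: 29 (2Z)-2-bromobut-2-en-1-ol
Product: 31 (2Z)-2-(hydroxymethyl)but-2-enoic acid, via dilithio species 30 (not isolated)
Conditions: t-BuLi (3.1 equiv), Et2O, −78 °C; CO2, −78 → 0 °C; then 1 M HCl
Reagents that add atoms: carbon dioxide, O=C=O
Why: Deprotonation and bromine–lithium exchange proceed with retention of configuration, and carboxylation of the vinyllithium places CO2H cis to CH3.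

Step 20
Reactants: 31 (2Z)-2-(hydroxymethyl)but-2-enoic acid
Product: 33 (2Z)-2-(TBS-oxymethyl)but-2-enoic acid, via bis-silyl ester 32 (not isolated)
Conditions: TBSCl (2.3 equiv), imidazole, DMF, rt; then H2O/MeOH/THF, AcOH (cat.), rt
Reagents that add atoms: tert-butyldimethylsilyl chloride, CC(C)(C)[Si](C)(C)Cl
Why: Silylation of both OH groups followed by selective hydrolysis of the far more labile silyl ester leaves the primary TBS ether and the Z geometry.

Step 21
Reactants: 25 (4R,5S)-4-{(1R)-2-[(2R,3R)-2-(TBS-oxymethyl)-3-ethenyloxiran-2-yl]-1-hydroxyethyl}-3-methylidene-5-[(1Z)-2-methylbuta-1,3-dien-1-yl]oxolan-2-one, 33 (2Z)-2-(TBS-oxymethyl)but-2-enoic acid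
Product: 35 (1R)-2-[(2R,3R)-2-(TBS-oxymethyl)-3-ethenyloxiran-2-yl]-1-{(2S,3R)-4-methylidene-2-[(1Z)-2-methylbuta-1,3-dien-1-yl]-5-oxooxolan-3-yl}ethyl (2Z)-2-(TBS-oxymethyl)but-2-enoate, via mixed anhydride 34 (not isolated)
Conditions: 33, 2,4,6-trichlorobenzoyl chloride, Et3N, toluene, rt; then 25, DMAP (0.3 equiv), toluene, rt
Reagents that add atoms: none
Why: Yamaguchi esterification through the mixed anhydride acylates the hindered C8 alcohol with retention at C8, and preforming the anhydride with little DMAP at rt limits Z→E isomerisation of the enoate.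

Step 22
Reactants: 35 (1R)-2-[(2R,3R)-2-(TBS-oxymethyl)-3-ethenyloxiran-2-yl]-1-{(2S,3R)-4-methylidene-2-[(1Z)-2-methylbuta-1,3-dien-1-yl]-5-oxooxolan-3-yl}ethyl (2Z)-2-(TBS-oxymethyl)but-2-enoate
Product: 36 (1R,6S,7R,8R,10R)-14-(TBS-oxy)-1,10-epoxy-8-{[(2Z)-2-(TBS-oxymethyl)but-2-enoyl]oxy}germacra-2Z,4Z,11(13)-trien-12,6-olide
Conditions: Grubbs II (10 mol %), 1,4-benzoquinone (20 mol %), CH2Cl2 (0.5 mM), 40 °C
Reagents that add atoms: none
Why: Ring-closing metathesis joins the two monosubstituted vinyl groups (the trisubstituted and electron-poor alkenes are inert), the cis-lactone pre-organises the chain and the strain of the ten-membered ring makes the new C2=C3 bond Z.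

Step 23
Reactants: 36 (1R,6S,7R,8R,10R)-14-(TBS-oxy)-1,10-epoxy-8-{[(2Z)-2-(TBS-oxymethyl)but-2-enoyl]oxy}germacra-2Z,4Z,11(13)-trien-12,6-olide
Product: 37 (1R,6S,7R,8R,10R)-1,10-epoxy-14-hydroxy-8-{[(2Z)-2-(hydroxymethyl)but-2-enoyl]oxy}germacra-2Z,4Z,11(13)-trien-12,6-olide (CNP0165856.1)
Conditions: TBAF/AcOH (1:1, 3 equiv), THF, 0 °C → rt
Reagents that add atoms: none
Why: Fluoride desilylation of both primary TBS ethers under acetic-acid buffering avoids Payne rearrangement, opening of the dienyl epoxide and Michael addition to the α-methylene lactone.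

## Compound list

1 | but-2-yne-1,4-diol | OCC#CCO | starting material
2 | 4-(4-methoxybenzyloxy)but-2-yn-1-ol | OCC#CCOCc1ccc(OC)cc1 | intermediate
3 | sodium 2,2-bis(2-methoxyethoxy)-3-(4-methoxybenzyloxymethyl)-2,5-dihydro-1,2-oxaaluminol-2-uide (cyclic vinylalanate, in situ) | [Na+].COCCO[Al-]1(OCCOC)OCC=C1COCc1ccc(OC)cc1 | intermediate
4 | (2Z)-3-iodo-4-(4-methoxybenzyloxy)but-2-en-1-ol | OC/C=C(\I)COCc1ccc(OC)cc1 | intermediate
5 | (2Z)-3-iodo-4-(4-methoxybenzyloxy)but-2-enal | O=C/C=C(\I)COCc1ccc(OC)cc1 | intermediate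
6 | (2Z)-2-iodo-1-(4-methoxybenzyloxy)penta-2,4-diene | C=C/C=C(\I)COCc1ccc(OC)cc1 | intermediate
7 | methyl (2R)-oxirane-2-carboxylate | COC(=O)[C@H]1CO1 | starting material
8 | [(1E)-1-(4-methoxybenzyloxymethyl)buta-1,3-dien-1-yl]lithium (Li cis to vinyl, in situ) | C=C/C=C(\[Li])COCc1ccc(OC)cc1 | intermediate
9 | bromo[(1Z)-1-(4-methoxybenzyloxymethyl)buta-1,3-dien-1-yl]magnesium (Mg cis to vinyl, in situ) | C=C/C=C(\[Mg]Br)COCc1ccc(OC)cc1 | intermediate
10 | methyl (2R,4E)-2-hydroxy-4-[(4-methoxybenzyloxy)methyl]hepta-4,6-dienoate | COC(=O)[C@H](O)C/C(COCc1ccc(OC)cc1)=C\C=C | intermediate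
11 | methyl (2R,4E)-4-[(4-methoxybenzyloxy)methyl]-2-(triethylsilyloxy)hepta-4,6-dienoate | COC(=O)[C@H](O[Si](CC)(CC)CC)C/C(COCc1ccc(OC)cc1)=C\C=C | intermediate
12 | methyl (2R,4E)-4-(hydroxymethyl)-2-(triethylsilyloxy)hepta-4,6-dienoate | COC(=O)[C@H](O[Si](CC)(CC)CC)C/C(CO)=C\C=C | intermediate
13 | methyl (2R)-3-[(2R,3R)-3-ethenyl-2-(hydroxymethyl)oxiran-2-yl]-2-(triethylsilyloxy)propanoate | C=C[C@H]1O[C@@]1(CO)C[C@@H](O[Si](CC)(CC)CC)C(=O)OC | intermediate
14 | methyl (2R)-3-[(2R,3R)-2-(tert-butyldimethylsilyloxymethyl)-3-ethenyloxiran-2-yl]-2-(triethylsilyloxy)propanoate | C=C[C@H]1O[C@@]1(CO[Si](C)(C)C(C)(C)C)C[C@@H](O[Si](CC)(CC)CC)C(=O)OC | intermediate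
15 | (2R)-3-[(2R,3R)-2-(tert-butyldimethylsilyloxymethyl)-3-ethenyloxiran-2-yl]-2-(triethylsilyloxy)propanal | C=C[C@H]1O[C@@]1(CO[Si](C)(C)C(C)(C)C)C[C@@H](O[Si](CC)(CC)CC)C=O | intermediate
16 | methyl prop-2-enoate (methyl acrylate) | C=CC(=O)OC | starting material
17 | methyl (4R)-5-[(2R,3R)-2-(tert-butyldimethylsilyloxymethyl)-3-ethenyloxiran-2-yl]-3-hydroxy-2-methylidene-4-(triethylsilyloxy)pentanoate (3-epimer mixture) | C=C[C@H]1O[C@@]1(CO[Si](C)(C)C(C)(C)C)C[C@@H](O[Si](CC)(CC)CC)C(O)C(=C)C(=O)OC | intermediate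
18 | methyl (2Z,4R)-2-(bromomethyl)-5-[(2R,3R)-2-(tert-butyldimethylsilyloxymethyl)-3-ethenyloxiran-2-yl]-4-(triethylsilyloxy)pent-2-enoate | C=C[C@H]1O[C@@]1(CO[Si](C)(C)C(C)(C)C)C[C@@H](O[Si](CC)(CC)CC)/C=C(\CBr)C(=O)OC | intermediate
19 | (2Z)-3-methylpent-2-en-4-yn-1-ol | C#C/C(C)=C\CO | starting material
20 | (2Z)-3-methylpenta-2,4-dien-1-ol | C=C/C(C)=C\CO | intermediate
21 | (2Z)-3-methylpenta-2,4-dienal (in situ) | C=C/C(C)=C\C=O | intermediate
22 | dibromo[(2Z,4R)-5-{(2R,3R)-2-(tert-butyldimethylsilyloxymethyl)-3-ethenyloxiran-2-yl}-2-(methoxycarbonyl)-4-(triethylsilyloxy)pent-2-en-1-yl]indium (in situ) | C=C[C@H]1O[C@@]1(CO[Si](C)(C)C(C)(C)C)C[C@@H](O[Si](CC)(CC)CC)/C=C(\C[In](Br)Br)C(=O)OC | intermediate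
23 | methyl (3S,4S,5Z)-3-{(1R)-2-[(2R,3R)-2-(tert-butyldimethylsilyloxymethyl)-3-ethenyloxiran-2-yl]-1-(triethylsilyloxy)ethyl}-4-hydroxy-6-methyl-2-methylideneocta-5,7-dienoate | COC(=O)C(=C)[C@@H]([C@@H](O)/C=C(C)\C=C)[C@H](O[Si](CC)(CC)CC)C[C@]1(CO[Si](C)(C)C(C)(C)C)O[C@@H]1C=C | intermediate
24 | (4S,5S)-4-{(1R)-2-[(2R,3R)-2-(tert-butyldimethylsilyloxymethyl)-3-ethenyloxiran-2-yl]-1-(triethylsilyloxy)ethyl}-3-methylidene-5-[(1Z)-2-methylbuta-1,3-dien-1-yl]oxolan-2-one | C=C1C(=O)O[C@@H](/C=C(C)\C=C)[C@H]1[C@H](O[Si](CC)(CC)CC)C[C@]2(CO[Si](C)(C)C(C)(C)C)O[C@@H]2C=C | intermediate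
25 | (4R,5S)-4-{(1R)-2-[(2R,3R)-2-(tert-butyldimethylsilyloxymethyl)-3-ethenyloxiran-2-yl]-1-hydroxyethyl}-3-methylidene-5-[(1Z)-2-methylbuta-1,3-dien-1-yl]oxolan-2-one | C=C1C(=O)O[C@@H](/C=C(C)\C=C)[C@H]1[C@H](O)C[C@]2(CO[Si](C)(C)C(C)(C)C)O[C@@H]2C=C | intermediate
26 | (2E)-but-2-enal (crotonaldehyde) | C/C=C/C=O | starting material
27 | 2,3-dibromobutanal (in situ) | CC(Br)C(Br)C=O | intermediate
28 | (2Z)-2-bromobut-2-enal | C/C=C(\Br)C=O | intermediate
29 | (2Z)-2-bromobut-2-en-1-ol | C/C=C(\Br)CO | intermediate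
30 | lithium (2E)-2-lithiobut-2-en-1-olate (Li cis to CH3, in situ) | C/C=C(\[Li])CO[Li] | intermediate
31 | (2Z)-2-(hydroxymethyl)but-2-enoic acid | C/C=C(/CO)C(=O)O | intermediate
32 | tert-butyldimethylsilyl (2Z)-2-(tert-butyldimethylsilyloxymethyl)but-2-enoate (in situ) | C/C=C(/CO[Si](C)(C)C(C)(C)C)C(=O)O[Si](C)(C)C(C)(C)C | intermediate
33 | (2Z)-2-(tert-butyldimethylsilyloxymethyl)but-2-enoic acid | C/C=C(/CO[Si](C)(C)C(C)(C)C)C(=O)O | intermediate
34 | (2Z)-2-(tert-butyldimethylsilyloxymethyl)but-2-enoic 2,4,6-trichlorobenzoic anhydride (in situ) | C/C=C(/CO[Si](C)(C)C(C)(C)C)C(=O)OC(=O)c1c(Cl)cc(Cl)cc1Cl | intermediate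
35 | (1R)-2-[(2R,3R)-2-(tert-butyldimethylsilyloxymethyl)-3-ethenyloxiran-2-yl]-1-{(2S,3R)-4-methylidene-2-[(1Z)-2-methylbuta-1,3-dien-1-yl]-5-oxooxolan-3-yl}ethyl (2Z)-2-(tert-butyldimethylsilyloxymethyl)but-2-enoate | C=C1C(=O)O[C@@H](/C=C(C)\C=C)[C@H]1[C@H](OC(=O)/C(=C\C)CO[Si](C)(C)C(C)(C)C)C[C@]2(CO[Si](C)(C)C(C)(C)C)O[C@@H]2C=C | intermediate
36 | (1R,6S,7R,8R,10R)-14-(tert-butyldimethylsilyloxy)-1,10-epoxy-8-{[(2Z)-2-(tert-butyldimethylsilyloxymethyl)but-2-enoyl]oxy}germacra-2Z,4Z,11(13)-trien-12,6-olide | C=C1C(=O)O[C@H]2/C=C(C)\C=C/[C@H]3O[C@@]3(CO[Si](C)(C)C(C)(C)C)C[C@@H](OC(=O)/C(=C\C)CO[Si](C)(C)C(C)(C)C)[C@@H]12 | intermediate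
37 | (1R,6S,7R,8R,10R)-1,10-epoxy-14-hydroxy-8-{[(2Z)-2-(hydroxymethyl)but-2-enoyl]oxy}germacra-2Z,4Z,11(13)-trien-12,6-olide (CNP0165856.1) | C=C1C(=O)O[C@H]2/C=C(C)\C=C/[C@H]3O[C@@]3(CO)C[C@@H](OC(=O)/C(=C\C)CO)[C@@H]12 | target

## Step count and risk

Total steps: 23. Longest linear sequence: 18 (steps 1–12, 14–16, 21–23).

Most likely to fail, first: step 14. The Barbier allylation must deliver both the syn relation and the right allyl face, and the Z-dienal and vinyl epoxide must survive the metal. The fallback sets out from 17 and comes back at 23. Acetylation (Ac2O, DMAP, pyridine) gives methyl (4R)-3-acetoxy-5-[(2R,3R)-2-(tert-butyldimethylsilyloxymethyl)-3-ethenyloxiran-2-yl]-2-methylidene-4-(triethylsilyloxy)pentanoate F1. Palladium-free copper-mediated SN2′ borylation (CuCl, LiCl, KOAc, B2pin2, DMF, rt) then gives the configurationally stable methyl (2E,4R)-5-[(2R,3R)-2-(tert-butyldimethylsilyloxymethyl)-3-ethenyloxiran-2-yl]-2-[(4,4,5,5-tetramethyl-1,3,2-dioxaborolan-2-yl)methyl]-4-(triethylsilyloxy)pent-2-enoate F2, with C8 cis to CH2B. Uncatalysed allylboration of dienal 21 (toluene, rt → 50 °C, aqueous NaHCO3 work-up) runs through a closed chair transition state whose alkene geometry cannot scramble, and gives the syn adduct 23.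

Second: step 22. Closing a ten-membered Z,Z-diene next to a vinyl epoxide may give oligomers, the E isomer or a truncated ring. The fallback sets out from 24 and comes back at 36; it closes the ring before the bulky ester is attached. Metathesis of the less encumbered silyl ether 24 under the same catalyst gives (1R,6S,7S,8R,10R)-14-(tert-butyldimethylsilyloxy)-1,10-epoxy-8-(triethylsilyloxy)germacra-2Z,4Z,11(13)-trien-12,6-olide F3. Buffered HF·pyridine then gives (1R,6S,7R,8R,10R)-14-(tert-butyldimethylsilyloxy)-1,10-epoxy-8-hydroxygermacra-2Z,4Z,11(13)-trien-12,6-olide F4, and Yamaguchi acylation with mixed anhydride 34 gives 36.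

Third: step 11. The Morita–Baylis–Hillman reaction of a hindered, epimerisable α-silyloxy aldehyde can be very slow. The fallback sets out from 15 and comes back at 17; it replaces amine catalysis by vinylalumination. Methyl propiolate with DIBAL-H/NMO (THF, 0 °C) gives [1-(methoxycarbonyl)ethenyl]bis(2-methylpropyl)aluminium F5, which adds to 15 at −78 → 0 °C within hours to give 17 directly.

## Further compounds

F1 | step 14 | methyl (4R)-3-acetoxy-5-[(2R,3R)-2-(tert-butyldimethylsilyloxymethyl)-3-ethenyloxiran-2-yl]-2-methylidene-4-(triethylsilyloxy)pentanoate | C=C[C@H]1O[C@@]1(CO[Si](C)(C)C(C)(C)C)C[C@@H](O[Si](CC)(CC)CC)C(OC(C)=O)C(=C)C(=O)OC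
F2 | step 14 | methyl (2E,4R)-5-[(2R,3R)-2-(tert-butyldimethylsilyloxymethyl)-3-ethenyloxiran-2-yl]-2-[(4,4,5,5-tetramethyl-1,3,2-dioxaborolan-2-yl)methyl]-4-(triethylsilyloxy)pent-2-enoate | C=C[C@H]1O[C@@]1(CO[Si](C)(C)C(C)(C)C)C[C@@H](O[Si](CC)(CC)CC)/C=C(\CB1OC(C)(C)C(C)(C)O1)C(=O)OC
F3 | step 22 | (1R,6S,7S,8R,10R)-14-(tert-butyldimethylsilyloxy)-1,10-epoxy-8-(triethylsilyloxy)germacra-2Z,4Z,11(13)-trien-12,6-olide | C=C1C(=O)O[C@H]2/C=C(C)\C=C/[C@H]3O[C@@]3(CO[Si](C)(C)C(C)(C)C)C[C@@H](O[Si](CC)(CC)CC)[C@@H]12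
F4 | step 22 | (1R,6S,7R,8R,10R)-14-(tert-butyldimethylsilyloxy)-1,10-epoxy-8-hydroxygermacra-2Z,4Z,11(13)-trien-12,6-olide | C=C1C(=O)O[C@H]2/C=C(C)\C=C/[C@H]3O[C@@]3(CO[Si](C)(C)C(C)(C)C)C[C@@H](O)[C@@H]12
F5 | step 11 | [1-(methoxycarbonyl)ethenyl]bis(2-methylpropyl)aluminium | C=C(C(=O)OC)[Al](CC(C)C)CC(C)C
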